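What is left of the open intermediate at 12.0 h is little: 5.1% in birch, 1.0% in larch. So the best of the new flask lies early, and we follow the rate of gain, not the amounts.

| setting | birch | elm | larch | flask |
|---|---|---|---|---|
| substrate | 0.010 M | 0.015 M | 0.020 M | 0.020 M |
| partner | 1.3 equiv | 1.3 equiv | 2 equiv | 1.30 equiv |
| remark | run made earlier | run made earlier | run made earlier |  |
| time |  |  |  | 10 h |

- birch (time / h: open intermediate / %, target / %): 0.133: 15.7, 0; 0.500: 32.4, 3.0; 2.50: 12.4, 19.9; 12.0: 5.1, 23.3
- elm (time / h: open intermediate / %, target / %): 0.133: 16.6, 0.2; 0.500: 29.1, 5.6; 2.50: 9.3, 18.6; 12.0: 3.8, 22.5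
- larch (time / h: open intermediate / %, target / %): 0.133: 17.7, 0; 0.500: 21.1, 10.6; 2.50: 2.0, 24.1; 12.0: 1.0, 23.1

(standard deviation of a reading: 1 percentage point)



* the best time, 10 h at the latest, for open intermediate
* the amount of open intermediate, in percent of the substrate charged, at that time

The runs start alike. Over the first leg, to 0.133 h, the open intermediate gains on average 1.25 /h, as a fraction of the charge, while partner ranges from 0.0130 M to 0.0400 M.

On the second leg, to 0.500 h, that gain rate is down by a factor 2.59 in birch, 3.66 in elm and 14.4 in larch, the largest. In powers of ten these are 0.413, 0.563 and 1.16 decades. Each run's decades over its partner charge give on average 29.9 /M. We call this the slowing strength: decades of gain rate lost per unit of partner molarity.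

The new flask holds 0.0260 M of partner, so we reckon 0.777 decades, a factor 5.99. The first leg gives 16.6% and the second adds 7.66%. Our own reckoning therefore puts the open intermediate in the new flask near 24.3% at 0.500 h. It sums gain over the two legs and counts no loss, so it gives an amount at that time and places no top.

The forecast says 0.45 h and 27%, higher than ours: “The 0.5 h reading falls with partner (32, 29, 21), which interpolates to about 26–27% for flask.”

The new flask peaks at 0.434 h with 27.0%.

    substrate ⇌ open intermediate (K = 1.20, k = 4.20 × 10⁻⁴ /s)
    partner → second intermediate (k = 4.20 × 10⁻⁴ /s)
    open intermediate + second intermediate ⇌ target (K = 1700 /M, k = 0.0600 /M/s)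
    target ⇌ isomer of the product (K = 3.10, k = 0.00260 /s)

That top is 2.7 percentage points above our reckoning for 0.500 h. The top of this flask is flat: at 0.542 h it still holds 26.3%. We put the slowing strength to use once more, on the neighbour flask with 0.050 M of substrate at the same equivalents, so 0.0650 M of partner. It gives a factor 87.8 and an amount of 17.2% at 0.500 h. That neighbour's best is 20.1%, higher by 2.9 points.

The earlier runs and the new flask are simulated with constants of no real substance; the scatter is artificial.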